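**Retrosynthetic overview**

- Numbering: ring A (arene) is counted from the bridge carbon: position 1 C–CH2 bridge, position 2 C–OH, position 3 C–prenyl, position 4 C–OH, position 5 C–isobutyryl, position 6 C–OMe; ring B (pyrone): position 1 O, position 2 C=O, position 3 C–bridge, position 4 C–OH, position 5 C–Me, position 6 C–Et.
- Feature: the hydroxyl at position 2 of ring A is ortho to the CH2 bridge that joins position 1 of ring A to position 3 of ring B, so its oxygen can close a six-membered lactone on the pyrone carbonyl (position 2 of ring B), and position 6 of ring A, next to the bridge, is a methyl ether; the target is therefore the ring-chain isomer of a 3-acyl-3,4-dihydrocoumarin.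
- Disconnections: the pyrone bond between positions 1 and 2 of ring B is traded for a lactone from the oxygen at position 2 of ring A to position 2 of ring B (translactonisation); the bond between positions 5 and 6 of ring B comes from C-acylation of a propanoyl CH2 with N-methoxy-N-methylpropanamide; the bridge CH2 comes from conjugate reduction of a 3-propanoylcoumarin.
- The coumarin is assembled from an aryne across positions 1 and 2 of ring A, DMF (the oxygen at position 2 and the bridge CH) and methyl 3-oxopentanoate (positions 2, 3, 4 and 5 of ring B with the methyl group at position 5); the silyl triflate is built from 5-methoxyresorcinol by three directed lithiations.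
- Ring order: ring A is bought; the lactone ring closes in step 9; ring B closes in step 12 while the lactone opens.

Key step: step 9

Remark: the target has no stereocentre. Stereocentres in 10, 19, 21, 24, 27 and 28 form without control, are drawn without configuration, and are all erased later.

**Route**

Step 1
Reactants: 1 5-methoxyresorcinol
Product: 2 1-methoxy-3,5-bis(methoxymethoxy)benzene
Conditions: NaH (2.4 equiv), MOMCl (2.4 equiv), DMF, 0 °C → rt
Reagents that add atoms: chloromethyl methyl ether, COCCl
Why: Williamson O-alkylation of both phenoxides installs the two MOM ethers that direct the later ortho-lithiations.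

Step 2
Reactants: 2 1-methoxy-3,5-bis(methoxymethoxy)benzene; 3 prenyl bromide
Product: 5 5-methoxy-1,3-bis(methoxymethoxy)-2-(3-methylbut-2-en-1-yl)benzene, via aryllithium 4 (not isolated)
Conditions: n-BuLi (1.1 equiv), THF, 0 °C → rt; then CuI (10 mol %), 3 (1.3 equiv), −78 °C → rt
Reagents that add atoms: none
Why: directed ortho-metalation should occur at the CH flanked by both MOM ethers (future position 3 of ring A), and copper-assisted SN2 allylation should give the linear prenyl arene.

Step 3
Reactants: 5 5-methoxy-1,3-bis(methoxymethoxy)-2-(3-methylbut-2-en-1-yl)benzene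
Product: 7 trimethyl[6-methoxy-2,4-bis(methoxymethoxy)-3-(3-methylbut-2-en-1-yl)phenyl]silane, via aryllithium 6 (not isolated)
Conditions: n-BuLi (1.2 equiv), TMEDA (1.2 equiv), THF, −20 → 0 °C; then Me3SiCl, −78 °C → rt
Reagents that add atoms: chlorotrimethylsilane, C[Si](C)(C)Cl
Why: the two remaining ring CH groups of 5 are equivalent by symmetry and each lies between OMOM and OMe, so directed ortho-metalation and silyl quench should place the silyl group at position 1 of ring A without a regiochemical issue.

Step 4
Reactants: 7 trimethyl[6-methoxy-2,4-bis(methoxymethoxy)-3-(3-methylbut-2-en-1-yl)phenyl]silane; 8 isobutyraldehyde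
Product: 10 racemic 1-[6-methoxy-2,4-bis(methoxymethoxy)-3-(3-methylbut-2-en-1-yl)-5-(trimethylsilyl)phenyl]-2-methylpropan-1-ol, via aryllithium 9 (not isolated)
Conditions: s-BuLi (1.2 equiv), TMEDA, THF, −78 → −40 °C; then 8, −78 °C; then H2O
Reagents that add atoms: none
Why: the last ring CH (position 5 of ring A, between OMOM and OMe) should be metalated by directed ortho-metalation and add 1,2 to the aldehyde; the carbinol centre forms racemic and is erased in step 5.

Step 5
Reactants: 10 racemic 1-[6-methoxy-2,4-bis(methoxymethoxy)-3-(3-methylbut-2-en-1-yl)-5-(trimethylsilyl)phenyl]-2-methylpropan-1-ol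
Product: 11 1-[6-methoxy-2,4-bis(methoxymethoxy)-3-(3-methylbut-2-en-1-yl)-5-(trimethylsilyl)phenyl]-2-methylpropan-1-one
Conditions: Dess–Martin periodinane (1.3 equiv), pyridine, CH2Cl2, 0 °C → rt
Reagents that add atoms: none
Why: pyridine-buffered Dess–Martin oxidation should convert the hindered benzylic alcohol to the ketone without acid that could cleave the aryl–silicon bond or the MOM ethers.

Step 6
Reactants: 11 1-[6-methoxy-2,4-bis(methoxymethoxy)-3-(3-methylbut-2-en-1-yl)-5-(trimethylsilyl)phenyl]-2-methylpropan-1-one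
Product: 13 1-[2,4-dihydroxy-6-methoxy-3-(3-methylbut-2-en-1-yl)-5-(trimethylsilyl)phenyl]-2-methylpropan-1-one, via bis(silyl ether) 12 (not isolated)
Conditions: Me3SiOTf (4 equiv), 2,2'-bipyridyl (6 equiv), CH3CN, 0 °C → rt; then H2O
Reagents that add atoms: none
Why: silyl triflate/bipyridyl cleavage of aryl MOM ethers runs through aryl silyl ethers without Brønsted acid, so the aryl–SiMe3 bond on this electron-rich ring (which HCl would protodesilylate) and the prenyl group should survive.

Step 7
Reactants: 13 1-[2,4-dihydroxy-6-methoxy-3-(3-methylbut-2-en-1-yl)-5-(trimethylsilyl)phenyl]-2-methylpropan-1-one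
Product: 14 3-hydroxy-5-methoxy-2-(3-methylbut-2-en-1-yl)-4-(2-methylpropanoyl)-6-(trimethylsilyl)phenyl trifluoromethanesulfonate
Conditions: Tf2O (1.05 equiv), pyridine, CH2Cl2, −78 → 0 °C
Reagents that add atoms: trifluoromethanesulfonic anhydride, O=S(=O)(OS(=O)(=O)C(F)(F)F)C(F)(F)F
Why: site-selective O-sulfonylation is expected because the hydroxyl at position 4 of ring A is tied up in a hydrogen bond to the isobutyryl carbonyl (as the 2-OH of 2,4-dihydroxyaryl ketones), leaving the hydroxyl at position 2 as the reactive phenol.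

Step 8
Reactants: 14 3-hydroxy-5-methoxy-2-(3-methylbut-2-en-1-yl)-4-(2-methylpropanoyl)-6-(trimethylsilyl)phenyl trifluoromethanesulfonate
Product: 15 5-methoxy-3-(methoxymethoxy)-2-(3-methylbut-2-en-1-yl)-4-(2-methylpropanoyl)-6-(trimethylsilyl)phenyl trifluoromethanesulfonate
Conditions: MOMCl (3 equiv), i-Pr2NEt (4 equiv), CH2Cl2, 0 → 40 °C
Reagents that add atoms: chloromethyl methyl ether, COCCl
Why: O-alkylation of the remaining chelated phenol under amine base, free of fluoride, masks the hydroxyl at position 4 of ring A so that no phenoxide competes for the aryne in step 9 or consumes base in step 11.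

Step 9
Reactants: 15 5-methoxy-3-(methoxymethoxy)-2-(3-methylbut-2-en-1-yl)-4-(2-methylpropanoyl)-6-(trimethylsilyl)phenyl trifluoromethanesulfonate; 16 N,N-dimethylformamide; 17 methyl 3-oxopentanoate
Product: 23 5-methoxy-7-(methoxymethoxy)-8-(3-methylbut-2-en-1-yl)-6-(2-methylpropanoyl)-3-propanoyl-2H-chromen-2-one, via aryne 18 (not isolated), via aminobenzoxetene 19 (not isolated), via amino quinone methide 20 (not isolated), via Mannich adduct 21 (not isolated), via benzylidene keto ester 22 (not isolated)
Conditions: CsF (4 equiv), 17 (1.5 equiv), DMF as solvent, 25 → 50 °C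
Reagents that add atoms: none
Why: Fluoride removes the silyl group and triflate leaves to give aryne 18 across positions 1 and 2 of ring A; the carbonyl oxygen of the solvent DMF attacks position 2 and the aryl anion at position 1 closes on the iminium carbon (formal [2+2]) to benzoxetene 19, which ring-opens to the amino ortho-quinone methide 20. The fluoride-generated enolate of 17 adds to the aminomethylidene carbon (21), dimethylamine is lost by E1cB (22), and the phenoxide at position 2 closes on the methyl ester to give coumarin 23. This is the known three-component coupling of arynes, formamides and ester-bearing active methylene compounds to coumarins, the aryne counterpart of a Knoevenagel coumarin synthesis from a salicylaldehyde. The one ring that remains is the lactone, closed by 6-exo-trig acyl substitution at the ester carbonyl (the four-membered ring of 19 is transient), and no stereocentre is formed. The step needs oxygen at position 2 and carbon at position 1: the inductively withdrawing methoxy group at position 6, next to position 1, distorts the aryne so that the nucleophile attacks the remote carbon (position 2) and the aryl anion develops at position 1, which should outweigh the steric bias of the prenyl group at position 3. DMF as solvent should outcompete the enolate for the aryne, and the oxygen at position 2 is the only one that can lactonise because position 6 carries a methyl ether.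

Step 10
Reactants: 23 5-methoxy-7-(methoxymethoxy)-8-(3-methylbut-2-en-1-yl)-6-(2-methylpropanoyl)-3-propanoyl-2H-chromen-2-one
Product: 24 racemic 5-methoxy-7-(methoxymethoxy)-8-(3-methylbut-2-en-1-yl)-6-(2-methylpropanoyl)-3-propanoyl-3,4-dihydro-2H-chromen-2-one
Conditions: Hantzsch ester (diethyl 2,6-dimethyl-1,4-dihydropyridine-3,5-dicarboxylate, 1.5 equiv), silica gel, toluene, 80 °C
Reagents that add atoms: none
Why: transfer hydrogenation by hydride delivery to carbon 4 of the doubly activated alkylidene β-keto lactone should spare the prenyl alkene, both ketones and the MOM ether; the stereocentre at carbon 3 is enolisable, racemic, and erased in step 12.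

Step 11
Reactants: 24 racemic 5-methoxy-7-(methoxymethoxy)-8-(3-methylbut-2-en-1-yl)-6-(2-methylpropanoyl)-3-propanoyl-3,4-dihydro-2H-chromen-2-one; 25 N-methoxy-N-methylpropanamide
Product: 28 5-methoxy-7-(methoxymethoxy)-8-(3-methylbut-2-en-1-yl)-3-(2-methyl-3-oxopentanoyl)-6-(2-methylpropanoyl)-3,4-dihydro-2H-chromen-2-one, via trilithium trienolate 26 (not isolated), via hemiaminal adduct 27 (not isolated)
Conditions: LiN(i-Pr)2 (3.3 equiv), THF, −78 → −20 °C; then 25 (1.2 equiv), −78 → 0 °C; then AcOH, −78 °C
Reagents that add atoms: none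
Why: γ-acylation of a β-dicarbonyl dianion (Claisen-type) is expected at the propanoyl CH carbon, the most basic and least hindered nucleophile, while the third equivalent of base only parks the isobutyryl α-CH as a hindered tetrasubstituted enolate that should not react with the amide; the chelated adduct 27 prevents over-addition, and the new stereocentres are uncontrolled and erased in step 12.

Step 12
Reactants: 28 5-methoxy-7-(methoxymethoxy)-8-(3-methylbut-2-en-1-yl)-3-(2-methyl-3-oxopentanoyl)-6-(2-methylpropanoyl)-3,4-dihydro-2H-chromen-2-one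
Product: 29 6-ethyl-4-hydroxy-3-{[2-hydroxy-6-methoxy-4-(methoxymethoxy)-3-(3-methylbut-2-en-1-yl)-5-(2-methylpropanoyl)phenyl]methyl}-5-methyl-2H-pyran-2-one
Conditions: DBU (2 equiv), toluene, 25 → 60 °C; then aq. NaH2PO4
Reagents that add atoms: none
Why: Proposed new method: DBU enolises the 1,3-diketone of 28; the enolate oxygen on the former amide carbon (future position 1 of ring B) adds 6-exo-trig to the aryl lactone carbonyl (position 2 of ring B) and the tetrahedral intermediate collapses with loss of the phenoxide at position 2 of ring A (alternatively E1cB loss of the phenoxide gives an acylketene that closes by oxa-6π electrocyclisation), and both paths end in the 4-hydroxy-2-pyrone. Exchange of an aryl ester for a conjugated, acidic pyrone held as its DBU salt should make the ring switch downhill. The closest known reaction is base-induced cyclisation of 3,5-dioxoalkanoate esters to 4-hydroxy-2-pyrones with loss of alkoxide; here the leaving group is the ring phenoxide of a dihydrocoumarin.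

Step 13
Reactants: 29 6-ethyl-4-hydroxy-3-{[2-hydroxy-6-methoxy-4-(methoxymethoxy)-3-(3-methylbut-2-en-1-yl)-5-(2-methylpropanoyl)phenyl]methyl}-5-methyl-2H-pyran-2-one
Product: 30 3-{[2,4-dihydroxy-6-methoxy-3-(3-methylbut-2-en-1-yl)-5-(2-methylpropanoyl)phenyl]methyl}-6-ethyl-4-hydroxy-5-methyl-2H-pyran-2-one (CNP0149198.0)
Conditions: HCl (3 M aq., cat.), MeOH, rt → 40 °C
Reagents that add atoms: none
Why: acetal cleavage of a MOM ether ortho to a chelating ketone is fast under dilute acid, mild enough that the prenyl group should not cyclise onto the neighbouring phenols.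

**Compound list**

1 | 5-methoxyresorcinol (5-methoxybenzene-1,3-diol) | COc1cc(O)cc(O)c1 | starting material
2 | 1-methoxy-3,5-bis(methoxymethoxy)benzene | COCOc1cc(OC)cc(OCOC)c1 | intermediate
3 | prenyl bromide (1-bromo-3-methylbut-2-ene) | CC(C)=CCBr | starting material
4 | [4-methoxy-2,6-bis(methoxymethoxy)phenyl]lithium (not isolated) | [Li]c1c(OCOC)cc(OC)cc1OCOC | intermediate
5 | 5-methoxy-1,3-bis(methoxymethoxy)-2-(3-methylbut-2-en-1-yl)benzene | COCOc1cc(OC)cc(OCOC)c1CC=C(C)C | intermediate
6 | [6-methoxy-2,4-bis(methoxymethoxy)-3-(3-methylbut-2-en-1-yl)phenyl]lithium (not isolated) | [Li]c1c(OC)cc(OCOC)c(CC=C(C)C)c1OCOC | intermediate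
7 | trimethyl[6-methoxy-2,4-bis(methoxymethoxy)-3-(3-methylbut-2-en-1-yl)phenyl]silane | COc1cc(OCOC)c(CC=C(C)C)c(OCOC)c1[Si](C)(C)C | intermediate
8 | isobutyraldehyde (2-methylpropanal) | CC(C)C=O | starting material
9 | [6-methoxy-2,4-bis(methoxymethoxy)-3-(3-methylbut-2-en-1-yl)-5-(trimethylsilyl)phenyl]lithium (not isolated) | [Li]c1c(OC)c([Si](C)(C)C)c(OCOC)c(CC=C(C)C)c1OCOC | intermediate
10 | racemic 1-[6-methoxy-2,4-bis(methoxymethoxy)-3-(3-methylbut-2-en-1-yl)-5-(trimethylsilyl)phenyl]-2-methylpropan-1-ol | COc1c([Si](C)(C)C)c(OCOC)c(CC=C(C)C)c(OCOC)c1C(O)C(C)C | intermediate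
11 | 1-[6-methoxy-2,4-bis(methoxymethoxy)-3-(3-methylbut-2-en-1-yl)-5-(trimethylsilyl)phenyl]-2-methylpropan-1-one | COc1c([Si](C)(C)C)c(OCOC)c(CC=C(C)C)c(OCOC)c1C(=O)C(C)C | intermediate
12 | 1-[6-methoxy-3-(3-methylbut-2-en-1-yl)-5-(trimethylsilyl)-2,4-bis(trimethylsilyloxy)phenyl]-2-methylpropan-1-one (not isolated) | COc1c([Si](C)(C)C)c(O[Si](C)(C)C)c(CC=C(C)C)c(O[Si](C)(C)C)c1C(=O)C(C)C | intermediate
13 | 1-[2,4-dihydroxy-6-methoxy-3-(3-methylbut-2-en-1-yl)-5-(trimethylsilyl)phenyl]-2-methylpropan-1-one | COc1c([Si](C)(C)C)c(O)c(CC=C(C)C)c(O)c1C(=O)C(C)C | intermediate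
14 | 3-hydroxy-5-methoxy-2-(3-methylbut-2-en-1-yl)-4-(2-methylpropanoyl)-6-(trimethylsilyl)phenyl trifluoromethanesulfonate | COc1c([Si](C)(C)C)c(OS(=O)(=O)C(F)(F)F)c(CC=C(C)C)c(O)c1C(=O)C(C)C | intermediate
15 | 5-methoxy-3-(methoxymethoxy)-2-(3-methylbut-2-en-1-yl)-4-(2-methylpropanoyl)-6-(trimethylsilyl)phenyl trifluoromethanesulfonate | COc1c([Si](C)(C)C)c(OS(=O)(=O)C(F)(F)F)c(CC=C(C)C)c(OCOC)c1C(=O)C(C)C | intermediate
16 | N,N-dimethylformamide | CN(C)C=O | starting material
17 | methyl 3-oxopentanoate | CCC(=O)CC(=O)OC | starting material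
18 | 3-methoxy-5-(methoxymethoxy)-6-(3-methylbut-2-en-1-yl)-4-(2-methylpropanoyl)-1,2-didehydrobenzene (not isolated) | COC1=C(C(=O)C(C)C)C(OCOC)=C(CC=C(C)C)C#C1 | intermediate
19 | racemic 2-(dimethylamino)-3-methoxy-5-(methoxymethoxy)-6-(3-methylbut-2-en-1-yl)-4-(2-methylpropanoyl)-2H-benzoxete (not isolated) | CN(C)C1Oc2c(CC=C(C)C)c(OCOC)c(C(=O)C(C)C)c(OC)c21 | intermediate
20 | 6-[(dimethylamino)methylidene]-5-methoxy-3-(methoxymethoxy)-2-(3-methylbut-2-en-1-yl)-4-(2-methylpropanoyl)cyclohexa-2,4-dien-1-one (not isolated) | CN(C)C=C1C(=O)C(CC=C(C)C)=C(OCOC)C(C(=O)C(C)C)=C1OC | intermediate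
21 | methyl 2-{(dimethylamino)[2-hydroxy-6-methoxy-4-(methoxymethoxy)-3-(3-methylbut-2-en-1-yl)-5-(2-methylpropanoyl)phenyl]methyl}-3-oxopentanoate, diastereomer mixture (not isolated) | CCC(=O)C(C(=O)OC)C(N(C)C)c1c(O)c(CC=C(C)C)c(OCOC)c(C(=O)C(C)C)c1OC | intermediate
22 | methyl (2Z)-2-{[2-hydroxy-6-methoxy-4-(methoxymethoxy)-3-(3-methylbut-2-en-1-yl)-5-(2-methylpropanoyl)phenyl]methylidene}-3-oxopentanoate, the lactonising isomer (not isolated) | CCC(=O)/C(C(=O)OC)=C/c1c(O)c(CC=C(C)C)c(OCOC)c(C(=O)C(C)C)c1OC | intermediate
23 | 5-methoxy-7-(methoxymethoxy)-8-(3-methylbut-2-en-1-yl)-6-(2-methylpropanoyl)-3-propanoyl-2H-chromen-2-one | CCC(=O)c1cc2c(OC)c(C(=O)C(C)C)c(OCOC)c(CC=C(C)C)c2oc1=O | intermediate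
24 | racemic 5-methoxy-7-(methoxymethoxy)-8-(3-methylbut-2-en-1-yl)-6-(2-methylpropanoyl)-3-propanoyl-3,4-dihydro-2H-chromen-2-one | CCC(=O)C1Cc2c(OC)c(C(=O)C(C)C)c(OCOC)c(CC=C(C)C)c2OC1=O | intermediate
25 | N-methoxy-N-methylpropanamide | CCC(=O)N(C)OC | starting material
26 | trilithium trienolate of 24 (lactone enolate, propanoyl dienolate terminus, isobutyryl enolate; not isolated) | CC=C(O[Li])C1=C(O[Li])Oc2c(CC=C(C)C)c(OCOC)c(C(O[Li])=C(C)C)c(OC)c2C1 | intermediate
27 | lithium N-methoxy-N-methyl hemiaminal adduct of 26 at the propanoyl carbon (not isolated) | CCC(O[Li])(N(C)OC)C(C)C(=O)C1=C(O[Li])Oc2c(CC=C(C)C)c(OCOC)c(C(O[Li])=C(C)C)c(OC)c2C1 | intermediate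
28 | 5-methoxy-7-(methoxymethoxy)-8-(3-methylbut-2-en-1-yl)-3-(2-methyl-3-oxopentanoyl)-6-(2-methylpropanoyl)-3,4-dihydro-2H-chromen-2-one, diastereomer and enol mixture | CCC(=O)C(C)C(=O)C1Cc2c(OC)c(C(=O)C(C)C)c(OCOC)c(CC=C(C)C)c2OC1=O | intermediate
29 | 6-ethyl-4-hydroxy-3-{[2-hydroxy-6-methoxy-4-(methoxymethoxy)-3-(3-methylbut-2-en-1-yl)-5-(2-methylpropanoyl)phenyl]methyl}-5-methyl-2H-pyran-2-one | CCc1oc(=O)c(Cc2c(O)c(CC=C(C)C)c(OCOC)c(C(=O)C(C)C)c2OC)c(O)c1C | intermediate
30 | 3-{[2,4-dihydroxy-6-methoxy-3-(3-methylbut-2-en-1-yl)-5-(2-methylpropanoyl)phenyl]methyl}-6-ethyl-4-hydroxy-5-methyl-2H-pyran-2-one | CCc1oc(=O)c(Cc2c(O)c(CC=C(C)C)c(O)c(C(=O)C(C)C)c2OC)c(O)c1C | target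

**Step count and risks**

Total step count: 13. Longest linear sequence: 13 steps (from 5-methoxyresorcinol).

Steps most likely to fail:

1. Step 12 (proposed ring switch). The acyl transfer may stall because the enolised tricarbonyl is a delocalised, weakly nucleophilic anion with a deactivated lactone carbonyl. Cleavage of the β-keto lactone by adventitious water (retro-Claisen, then decarboxylation) may also outrun it. The fallback sets out from 15 (using 17 and 25) and returns at 29, using known reactions only. The aryne from 15 is generated with CsF in DMF without a carbon nucleophile, and the DMF adduct is hydrolysed with water to the salicylaldehyde F1. In parallel the dianion of 17 (NaH, then n-BuLi, THF) is acylated with 25 to methyl 4-methyl-3,5-dioxoheptanoate F2. DBU in hot toluene closes this to 6-ethyl-4-hydroxy-5-methyl-2H-pyran-2-one F3. Reductive Knoevenagel alkylation of F3 with F1 (L-proline cat., Hantzsch ester, CH2Cl2) should then give 29, and step 13 follows.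

2. Step 9 (key step). The keto ester enolate may add directly to the aryne (C-arylation or acyl-alkylation) in competition with DMF. The DMF oxygen may attack position 1 of ring A instead of position 2 because of the prenyl group next to position 2. A second keto ester may add to carbon 4 of the coumarin. The fallback sets out from 11 and returns at 23 without an aryne. HCl in MeOH removes both MOM ethers and, by ipso-protodesilylation, the silyl group, to give the resorcinol ketone F4. Magnesium-mediated ortho-formylation (MgCl2, Et3N, paraformaldehyde, CH3CN, reflux) at the only free ring position (position 1 of ring A) gives the dihydroxy salicylaldehyde F5. Knoevenagel condensation and lactonisation with 17 (piperidine cat., EtOH) gives the 7-hydroxycoumarin F6. MOMCl and i-Pr2NEt then give 23.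

3. Step 11. Proton transfer from the enolisable amide to the strongly basic dienolate may be faster than C-acylation, returning 24. Slow acylation may also let the isobutyryl enolate compete. The fallback sets out from 24 and returns at 28. The same trienolate 26 is treated with propanal at −78 °C, where aldol addition is much faster than proton transfer, to give the hydroxy keto lactone F7 after a cold AcOH quench. F7 is oxidised at once with Dess–Martin periodinane (pyridine, CH2Cl2) to 28.

**Further compounds**

F1 | step 12 | 2-hydroxy-6-methoxy-4-(methoxymethoxy)-3-(3-methylbut-2-en-1-yl)-5-(2-methylpropanoyl)benzaldehyde | COc1c(C=O)c(O)c(CC=C(C)C)c(OCOC)c1C(=O)C(C)C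
F2 | step 12 | methyl 4-methyl-3,5-dioxoheptanoate | CCC(=O)C(C)C(=O)CC(=O)OC
F3 | step 12 | 6-ethyl-4-hydroxy-5-methyl-2H-pyran-2-one | CCc1oc(=O)cc(O)c1C
F4 | step 9 | 1-[2,4-dihydroxy-6-methoxy-3-(3-methylbut-2-en-1-yl)phenyl]-2-methylpropan-1-one | COc1cc(O)c(CC=C(C)C)c(O)c1C(=O)C(C)C
F5 | step 9 | 2,4-dihydroxy-6-methoxy-3-(3-methylbut-2-en-1-yl)-5-(2-methylpropanoyl)benzaldehyde | COc1c(C=O)c(O)c(CC=C(C)C)c(O)c1C(=O)C(C)C
F6 | step 9 | 7-hydroxy-5-methoxy-8-(3-methylbut-2-en-1-yl)-6-(2-methylpropanoyl)-3-propanoyl-2H-chromen-2-one | CCC(=O)c1cc2c(OC)c(C(=O)C(C)C)c(O)c(CC=C(C)C)c2oc1=O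
F7 | step 11 | 3-(3-hydroxy-2-methylpentanoyl)-5-methoxy-7-(methoxymethoxy)-8-(3-methylbut-2-en-1-yl)-6-(2-methylpropanoyl)-3,4-dihydro-2H-chromen-2-one, diastereomer mixture | CCC(O)C(C)C(=O)C1Cc2c(OC)c(C(=O)C(C)C)c(OCOC)c(CC=C(C)C)c2OC1=O
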